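**Retrosynthetic overview**
- The only ring is bought: phloroglucinol 1 supplies the carbocycle, so no ring is formed in the route.
- The C-acyl bond comes from Friedel–Crafts acylation of 1 by propionyl chloride 2, giving flopropione 3.
- Each of the three C-prenyl groups is traced back, through an aromatic Claisen [3,3] shift, to an aryl–O–C(CH3)2–CH=CH2 ether bond at the 4-oxygen, made from 2-methylbut-3-en-2-ol 4 (key disconnection: C–O).
- Three C–O formation/[3,3] operations follow, each with one equivalent of 4: 3 → 5 → 6, then 6 → 7 → 8, then 8 → 9 → 10. The third shift enters a prenyl-bearing carbon and dearomatises the ring to postlupulone 10.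

Assumption: postlupulone has no stereocentre (the quaternary ring carbon carries two identical prenyl groups), so it is achiral and there is no enantiomer to select; the SMILES is read as one tautomer of the enolised β-triketone.

**Step 1**
Reactants: 1 phloroglucinol; 2 propionyl chloride (1.05 equiv)
Product: 3 flopropione (1-(2,4,6-trihydroxyphenyl)propan-1-one)
Conditions: AlCl3 (3.5 equiv), PhNO2, 65 °C, 3 h; then ice/1 M HCl
Reagents that add atoms: none
Why: Friedel–Crafts acylation of the symmetrical triphenol stops at mono-C-acylation because the first acyl group, chelated to aluminium, deactivates the ring; no stereocentre is formed.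

**Step 2**
Reactants: 3 flopropione (1.5 equiv, excess recovered); 4 2-methylbut-3-en-2-ol (1.0 equiv)
Product: 6 3-prenylflopropione, via flopropione 4-O-(1,1-dimethylallyl) ether 5 (not isolated)
Conditions: Pd2(dba)3 (2.5 mol %), Xantphos (6 mol %), 4 Å MS, 1,4-dioxane, 100 °C, sealed tube, 4 added in four portions over 2 h, then 8 h
Reagents that add atoms: none
Why: Proposed new method: the acidic 4-OH of 3 (a vinylogous carboxylic acid) protonates the tertiary allylic alcohol so that zerovalent palladium ionises it without added activator to a (1,1-dimethylallyl)palladium cation/phenoxide ion pair, whose oxygen collapses on the more substituted allyl terminus (new C–O bond, ether 5), and at 100 °C the ether undergoes aromatic Claisen rearrangement into the free ortho carbon and tautomerises irreversibly to the n-prenyl phenol 6, while any linear O-prenyl ether is re-ionised by palladium and fed back and the excess of 3 holds back a second prenylation; the closest known reaction types are the dehydrative Tsuji–Trost allylation of acidic pronucleophiles by free allylic alcohols and the palladium-catalysed O-(1,1-dimethylallyl)ation of phenols by tertiary allyl carbonates followed by thermal aromatic Claisen rearrangement; no stereocentre is formed.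

**Step 3**
Reactants: 6 3-prenylflopropione; 4 2-methylbut-3-en-2-ol (1.1 equiv)
Product: 8 3,5-diprenylflopropione, via 3-prenylflopropione 4-O-(1,1-dimethylallyl) ether 7 (not isolated)
Conditions: Pd2(dba)3 (2.5 mol %), Xantphos (6 mol %), 4 Å MS, 1,4-dioxane, 100 °C, sealed tube, 12 h
Reagents that add atoms: none
Why: Proposed new method: the same activator-free ionisation of 4 by zerovalent palladium, triggered by the acidic 4-OH of 6, gives the tertiary ether 7 by O-attack on the more substituted allyl terminus, and its aromatic Claisen [3,3] shift goes to the unsubstituted ortho carbon, where rearomatisation by tautomerisation makes it irreversible and delivers 8 (an ether formed at the 6-oxygen rearranges into the same carbon); the closest known reaction types are the dehydrative Tsuji–Trost allylation with free allylic alcohols and the palladium-catalysed O-(1,1-dimethylallyl)ation/Claisen sequence of phenols with tertiary allyl carbonates; no stereocentre is formed.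

**Step 4**
Reactants: 8 3,5-diprenylflopropione; 4 2-methylbut-3-en-2-ol (1.2 equiv)
Product: 10 postlupulone, via 3,5-diprenylflopropione 4-O-(1,1-dimethylallyl) ether 9 (not isolated)
Conditions: Pd2(dba)3 (5 mol %), Xantphos (12 mol %), 4 Å MS, 1,4-dioxane, 110 °C, sealed tube, 16 h
Reagents that add atoms: none
Why: Proposed new method: the 4-OH of 8 again lets zerovalent palladium ionise 4 and the ion pair closes to the crowded tertiary ether 9 (C–O bond), whose Claisen [3,3] shift can only enter a prenyl-bearing ortho carbon, so it creates the quaternary gem-diprenyl carbon and a cyclohexadienone that cannot rearomatise and is trapped by tautomerisation as the chelated β-triketone enol 10, an irreversible sink (direct C-attack of the phenoxide carbon of 8 on the prenylpalladium cation gives the same product); the closest known reaction types are the dehydrative Tsuji–Trost allylation with free allylic alcohols, the aromatic Claisen rearrangement into an occupied ortho position and the dearomatising C-prenylation of acylphloroglucinols; the new quaternary carbon bears two identical prenyl groups, so no stereocentre is formed.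

**Compound list**
1 | phloroglucinol (benzene-1,3,5-triol) | Oc1cc(O)cc(O)c1 | starting material
2 | propionyl chloride (propanoyl chloride) | CCC(=O)Cl | starting material
3 | flopropione, 1-(2,4,6-trihydroxyphenyl)propan-1-one | CCC(=O)c1c(O)cc(O)cc1O | intermediate
4 | 2-methylbut-3-en-2-ol | CC(C)(O)C=C | starting material
5 | flopropione 4-O-(1,1-dimethylallyl) ether, 1-[2,6-dihydroxy-4-(2-methylbut-3-en-2-yloxy)phenyl]propan-1-one | CCC(=O)c1c(O)cc(OC(C)(C)C=C)cc1O | intermediate
6 | 3-prenylflopropione, 1-[2,4,6-trihydroxy-3-(3-methylbut-2-en-1-yl)phenyl]propan-1-one | CCC(=O)c1c(O)cc(O)c(CC=C(C)C)c1O | intermediate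
7 | 3-prenylflopropione 4-O-(1,1-dimethylallyl) ether, 1-[2,6-dihydroxy-3-(3-methylbut-2-en-1-yl)-4-(2-methylbut-3-en-2-yloxy)phenyl]propan-1-one | CCC(=O)c1c(O)cc(OC(C)(C)C=C)c(CC=C(C)C)c1O | intermediate
8 | 3,5-diprenylflopropione, 1-[2,4,6-trihydroxy-3,5-bis(3-methylbut-2-en-1-yl)phenyl]propan-1-one | CCC(=O)c1c(O)c(CC=C(C)C)c(O)c(CC=C(C)C)c1O | intermediate
9 | 3,5-diprenylflopropione 4-O-(1,1-dimethylallyl) ether, 1-[2,6-dihydroxy-3,5-bis(3-methylbut-2-en-1-yl)-4-(2-methylbut-3-en-2-yloxy)phenyl]propan-1-one | CCC(=O)c1c(O)c(CC=C(C)C)c(OC(C)(C)C=C)c(CC=C(C)C)c1O | intermediate
10 | postlupulone, 3,5-dihydroxy-4,6,6-tris(3-methylbut-2-en-1-yl)-2-propanoylcyclohexa-2,4-dien-1-one | CCC(=O)C1=C(O)C(CC=C(C)C)=C(O)C(CC=C(C)C)(CC=C(C)C)C1=O | target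

**Count**
Total steps: 4. Longest linear sequence: 4.

**Steps most likely to fail**

1. Step 4 (proposed new step, dearomatising third prenylation). The 4-oxygen of 8 is flanked by two prenyl groups, so forming the crowded ether 9 and its shift into an occupied carbon is the slowest of the three cycles. Loss of the allyl fragment as isoprene and addition of a fourth prenyl group to 10 are the main side reactions. The fallback uses known chemistry, sets out from 8 and comes back at 10. Alcohol 4 is converted by 48 % aqueous HBr at 0 °C (allylic transposition) into prenyl bromide F2. The sodium salt of 8 (NaOMe, MeOH, 0 °C) is then C-alkylated at a prenyl-bearing ring carbon by F2, the classical dearomatising alkylation that turns deoxyhumulone-type phenols into lupulones.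

2. Step 2 (proposed new step, first prenylation). The free tertiary alcohol may not ionise fast enough, and product 6 is as reactive as 3, so some 8 forms despite the excess of 3. The fallback uses known chemistry, sets out from 3 and comes back at 6. Alcohol 4 is deprotonated (n-BuLi, THF, 0 °C) and treated with Boc2O to give tert-butyl 2-methylbut-3-en-2-yl carbonate F1. Phenol 3 is O-alkylated by F1 under the established kinetic conditions (Pd(PPh3)4 5 mol %, THF, 0 °C), and ether 5 is isolated. Heating 5 alone in toluene at 110 °C gives 6 by aromatic Claisen rearrangement, so each of the two events is controlled separately.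

3. Step 3 (proposed new step, second prenylation). Ether 7 may in part rearrange into the prenyl-bearing carbon instead of the free one, and some over-prenylation to 10 is possible. The fallback uses known chemistry, sets out from 6 and comes back at 8. Phenol 6 is C-prenylated directly by 4 under acid catalysis (BF3·OEt2 0.3 equiv, 1,4-dioxane, 20 °C), the established Friedel–Crafts prenylation of acylphloroglucinols at the free ring carbon. This forms the C–C bond without any ether intermediate, and no new compound is made on the way (F0).

**Further compounds**
F1 | step 2 | tert-butyl 2-methylbut-3-en-2-yl carbonate | CC(C)(C)OC(=O)OC(C)(C)C=C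
F0 | step 3 | none | none
F2 | step 4 | prenyl bromide (1-bromo-3-methylbut-2-ene) | CC(C)=CCBr
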